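The C5,C7-dioxygenated A ring (C4a, C5, C6, C7, C8, C8a) is a cyclised tricarbonyl chain, so the route rests on disconnecting its C5–C6 bond. The precursor is a pyrano[4,3-b]pyran-4,5-dione: the finished 3-aryl-4-pyranone C ring fused to a 6-methyl-2-pyranone whose lactone carbonyl is the future C5 and whose methyl group is the future C6. In one operation magnesium methoxide opens the lactone to an ester plus an acetonyl ketone, closes C5–C6 by intramolecular Claisen condensation and lets the ring aromatise, so the unprotected target forms directly. The precursor is assembled in three steps from triacetic acid lactone and a prenylated arylacetic acid.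

Key step: step 4

Remark: the target has no stereocentre and no stereogenic double bond (the prenyl alkene carries two identical methyl groups), so it is achiral and no enantioselective step is needed.

Step 1
Reactants: 1 bromo acid (2-(3-bromo-4-methoxyphenyl)acetic acid); 2 prenylboronic acid pinacol ester (4,4,5,5-tetramethyl-2-(3-methylbut-2-enyl)-1,3,2-dioxaborolane)
Product: 3 prenyl acid (2-[4-methoxy-3-(3-methylbut-2-enyl)phenyl]acetic acid)
Conditions: 2 (1.5 equiv), Pd-PEPPSI-IPent (2 mol%), 5 M aq KOH (4 equiv), THF, 70 °C; then 1 M HCl, 0 °C
Reagents that add atoms: none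
Why: Suzuki–Miyaura coupling of the aryl bromide (present as its potassium carboxylate) with the allylic boronate, in which the bulky NHC ligand should direct C–C bond formation to the unsubstituted α-carbon of the allyl unit and so give the linear prenyl arene and not the 1,1-dimethylallyl isomer.

Step 2
Reactants: 3 prenyl acid; 4 triacetic acid lactone (4-hydroxy-6-methyl-2H-pyran-2-one)
Product: 6 C-acyl pyranone (4-hydroxy-3-{2-[4-methoxy-3-(3-methylbut-2-enyl)phenyl]acetyl}-6-methyl-2H-pyran-2-one), via enol ester 5 (not isolated)
Conditions: DCC (1.1 equiv), DMAP (0.3 equiv), PhMe, rt then 80 °C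
Reagents that add atoms: none
Why: Steglich-type carbodiimide activation should acylate O4 to give enol ester 5, and DMAP then mediates the O→C acyl shift (Fries-type rearrangement through an acylpyridinium/pyranone enolate pair) to C3, the carbon between the lactone carbonyl and the enol carbon, with the hydrogen-bonded tricarbonyl 6 as the thermodynamic sink.

Step 3
Reactants: 6 C-acyl pyranone; 7 N,N-dimethylformamide dimethyl acetal
Product: 9 pyranopyrandione (3-[4-methoxy-3-(3-methylbut-2-enyl)phenyl]-7-methyl-4H,5H-pyrano[4,3-b]pyran-4,5-dione), via enaminone 8 (not isolated)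
Conditions: 7 (1.5 equiv), PhMe, 70 °C; concentrate; AcOH, 60 °C
Reagents that add atoms: none
Why: Condensation of the amide acetal at the benzylic methylene (the most acidic C–H, flanked by the aryl ring and the ketone) should give enaminone 8, and acid-promoted addition–elimination of the C4 enol oxygen at the aminomethylene carbon expels dimethylamine and closes the 4-pyranone ring, which is the enaminone annulation used to turn 2-hydroxydeoxybenzoins into isoflavones.

Step 4
Reactants: 9 pyranopyrandione
Product: 12 target isoflavone (5,7-dihydroxy-3-[4-methoxy-3-(3-methylbut-2-enyl)phenyl]-4H-chromen-4-one), via ring-opened methyl ester 10 (not isolated), via chromene-4,5,7-trione 11 (not isolated)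
Conditions: Mg(OMe)2 (5 equiv), dry MeOH, 0 °C → reflux, Ar; then 1 M HCl, 0 °C
Reagents that add atoms: none
Why: Methoxide adds to the lactone carbonyl C5 and the C5–O6 bond breaks, giving ester 10 as the magnesium enolate of its acetonyl ketone; proton exchange then places the carbanion on the terminal methyl group, which attacks the ester carbonyl, expels methoxide and forms C5–C6. The carbocycle closes in the 6-(enolendo)-exo-trig mode, and trione 11 tautomerises at once to the 5,7-dihydroxy arene, held as its magnesium phenoxide, which makes the sequence irreversible. The closest known reaction type is the alkoxide-mediated recyclisation of 4-oxygenated 2-pyranones and 3,5-diketo esters to resorcinols and phloroglucinols by Claisen condensation, together with the Dieckmann-type closure of δ-keto esters to cyclohexane-1,3-diones. No stereocentre is created. Two selectivities are needed: methoxide must cleave the lactone and leave the 4-pyranone intact, and the carbanion must choose the ester over the C4 ketone. The first should hold because C5 is the only acyl carbon with a leaving group, while conjugate additions at C2, C7 or C8a should be reversible in dry methanol and only the Claisen channel ends in an arene; the second because attack at C4 would give a strained bridged aldolate with a bridgehead alkene, whereas magnesium chelation of the C4 carbonyl and the ester activates the ester.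

Compound list
1 | 2-(3-bromo-4-methoxyphenyl)acetic acid | COc1ccc(CC(=O)O)cc1Br | starting material
2 | 4,4,5,5-tetramethyl-2-(3-methylbut-2-enyl)-1,3,2-dioxaborolane (prenylboronic acid pinacol ester) | CC(C)=CCB1OC(C)(C)C(C)(C)O1 | starting material
3 | 2-[4-methoxy-3-(3-methylbut-2-enyl)phenyl]acetic acid | COc1ccc(CC(=O)O)cc1CC=C(C)C | intermediate
4 | 4-hydroxy-6-methyl-2H-pyran-2-one (triacetic acid lactone) | CC1=CC(O)=CC(=O)O1 | starting material
5 | 6-methyl-2-oxo-2H-pyran-4-yl 2-[4-methoxy-3-(3-methylbut-2-enyl)phenyl]acetate (enol ester) | CC1=CC(OC(=O)Cc2ccc(OC)c(CC=C(C)C)c2)=CC(=O)O1 | intermediate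
6 | 4-hydroxy-3-{2-[4-methoxy-3-(3-methylbut-2-enyl)phenyl]acetyl}-6-methyl-2H-pyran-2-one | CC1=CC(O)=C(C(=O)Cc2ccc(OC)c(CC=C(C)C)c2)C(=O)O1 | intermediate
7 | N,N-dimethylformamide dimethyl acetal (1,1-dimethoxy-N,N-dimethylmethanamine) | COC(OC)N(C)C | starting material
8 | 3-{3-(dimethylamino)-2-[4-methoxy-3-(3-methylbut-2-enyl)phenyl]prop-2-enoyl}-4-hydroxy-6-methyl-2H-pyran-2-one (enaminone; geometry of the push–pull C=C not defined, either isomer cyclises) | CC1=CC(O)=C(C(=O)C(=CN(C)C)c2ccc(OC)c(CC=C(C)C)c2)C(=O)O1 | intermediate
9 | 3-[4-methoxy-3-(3-methylbut-2-enyl)phenyl]-7-methyl-4H,5H-pyrano[4,3-b]pyran-4,5-dione | CC1=CC2=C(C(=O)O1)C(=O)C(c1ccc(OC)c(CC=C(C)C)c1)=CO2 | intermediate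
10 | methyl 5-[4-methoxy-3-(3-methylbut-2-enyl)phenyl]-4-oxo-2-(2-oxopropyl)-4H-pyran-3-carboxylate | COC(=O)C1=C(CC(C)=O)OC=C(c2ccc(OC)c(CC=C(C)C)c2)C1=O | intermediate
11 | 3-[4-methoxy-3-(3-methylbut-2-enyl)phenyl]-6H-chromene-4,5,7(8H)-trione | O=C1CC(=O)C2=C(C1)OC=C(c1ccc(OC)c(CC=C(C)C)c1)C2=O | intermediate
12 | 5,7-dihydroxy-3-[4-methoxy-3-(3-methylbut-2-enyl)phenyl]-4H-chromen-4-one | COc1ccc(-c2coc3cc(O)cc(O)c3c2=O)cc1CC=C(C)C | target

Total step count: 4
Longest linear sequence: 4 steps (1 → 3 → 6 → 9 → 12)

Steps most likely to fail

Step 4. Methoxide may add in conjugate fashion to the 4-pyranone (C2 or C8a), open that ring and lose the C2 carbon by retro-Claisen cleavage. The sequence may also stall at the ring-opened ester, because the terminal methyl group is deprotonated slowly once the more acidic C8 methylene is ionised. The fallback sets out from bromo acid 1 and takes the A ring from phloroglucinol. Friedel–Crafts acylation of phloroglucinol with 1 in BF3·OEt2 at 85 °C should give the deoxybenzoin 2-(3-bromo-4-methoxyphenyl)-1-(2,4,6-trihydroxyphenyl)ethan-1-one F1; no acid-labile prenyl group is present at this stage. One-carbon annulation with DMF, BF3·OEt2 and MsCl at 70 °C should give the bromo-isoflavone 3-(3-bromo-4-methoxyphenyl)-5,7-dihydroxy-4H-chromen-4-one F2. An α-selective Suzuki–Miyaura prenylation with boronate 2, run with aqueous K3PO4 in THF at 60 °C to spare the isoflavone ring, comes back to the route at target 12.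

Step 3. The acetal may transfer a methyl group to the acidic C4 enol, condensation may occur at the C6 methyl group, or the enaminone may fail to close completely. The fallback sets out from 6 and brings in the carbon by Claisen formylation. The polyanion of 6 (LiHMDS, 3.2 equiv, THF, −78 °C) is C-formylated at the benzylic carbon with ethyl formate. Acidic work-up should give the hydroxymethylene ketone 4-hydroxy-3-{3-hydroxy-2-[4-methoxy-3-(3-methylbut-2-enyl)phenyl]prop-2-enoyl}-6-methyl-2H-pyran-2-one F3. A separate cyclodehydration in AcOH at 60 °C closes the 4-pyranone and comes back to the route at 9.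

Step 1. The α/γ regioselectivity of the allylic boronate coupling may erode, giving the 1,1-dimethylallyl isomer, or the boronate may protodeboronate before it couples. The fallback sets out from 1 and builds the prenyl group in two operations with no regiochemical question. Suzuki–Miyaura coupling with allylboronic acid pinacol ester (Pd(dppf)Cl2, K2CO3, dioxane–water, 80 °C) should give the allyl arene 2-[4-methoxy-3-(prop-2-enyl)phenyl]acetic acid F4. Olefin cross-metathesis with 2-methyl-2-butene (second-generation ruthenium benzylidene catalyst, CH2Cl2, 40 °C) converts the allyl into the prenyl group and comes back to the route at 3.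

Further compounds
F1 | step 4 | 2-(3-bromo-4-methoxyphenyl)-1-(2,4,6-trihydroxyphenyl)ethan-1-one | COc1ccc(CC(=O)c2c(O)cc(O)cc2O)cc1Br
F2 | step 4 | 3-(3-bromo-4-methoxyphenyl)-5,7-dihydroxy-4H-chromen-4-one | COc1ccc(-c2coc3cc(O)cc(O)c3c2=O)cc1Br
F3 | step 3 | 4-hydroxy-3-{3-hydroxy-2-[4-methoxy-3-(3-methylbut-2-enyl)phenyl]prop-2-enoyl}-6-methyl-2H-pyran-2-one | CC1=CC(O)=C(C(=O)C(=CO)c2ccc(OC)c(CC=C(C)C)c2)C(=O)O1
F4 | step 1 | 2-[4-methoxy-3-(prop-2-enyl)phenyl]acetic acid | COc1ccc(CC(=O)O)cc1CC=C
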